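**Strategy.** The route rests on the C8–C9 bond of the ten-membered carbocycle. C8 and C10 are 1,3-related oxygenated ring carbons flanking C9, and the butenolide (C6, C7, C11, C12) can be carried as a furan. A 2-substituted allyl unit on C1 (C9, C10, C14) is therefore added to a furan C8 aldehyde. One chromium-mediated Barbier closure forms C8–C9, the ten-membered ring and the C8 carbinol, and leaves an exocyclic C10 methylene for the tertiary alcohol. The precursor is a cis-2,5-disubstituted oxolane (C1–C4 plus oxygen, from (R)-linalool) carrying a 2-(bromomethyl)vinyl group on C1 and, on C4, a methyl and a CH2 link to a 3-formyl-4-(silyloxymethyl)furan.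

Key step: step 14

Remark on numbering: locants follow the germacrane skeleton (C1 = oxolane CH next to C10; C4 = oxolane carbon bearing the methyl group; C5 = carbon between C4 and the furan; C6, C7, C11, C12 = furan or butenolide carbons; C8 = carbinol carbon; C13 = oxymethyl carbon on C11; C14 = carbon on C10). Centres that are destroyed later (oxirane carbon in 5–18, C5 in 15–17, C6 and C12 in 32–34) are carried as epimer mixtures and left unspecified in the SMILES.

Assumption: the D-fructose-derived Shi ketone epoxidises the Me2C=CH–CH2 alkene of 1 on the face that gives the (6R) oxirane, as with other trisubstituted alkenes of this type.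

**Route**

Step 1
Reactants: 1 (R)-linalool
Product: 3 cis-linalool oxide [2-((2S,5R)-5-ethenyl-5-methyloxolan-2-yl)propan-2-ol], via (3R,6R)-6,7-epoxylinalool 2 (not isolated)
Conditions: D-fructose-derived Shi ketone (30 mol%), KHSO5, K2CO3, Bu4NHSO4, MeCN/CH2(OMe)2/aq. Na2B4O7 buffer, 0 °C; then CSA (cat.), CH2Cl2, 0 °C
Reagents that add atoms: potassium peroxymonosulfate, [K+].[O-]S(=O)(=O)OO
Why: Shi epoxidation oxidises only the electron-rich trisubstituted alkene under reagent control to the (6R) epoxide, and acid-catalysed 5-exo opening by the tertiary hydroxyl inverts C6, so the new oxolane carbon is (2S) with hydroxypropyl and vinyl cis, while the carbinol centre of 1 becomes the untouched (5R) carbon; the minor pyranoid isomer from 6-endo opening is removed by chromatography.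

Step 2
Reactants: 3 cis-linalool oxide
Product: 4 (2R,5S)-2-ethenyl-2-methyl-5-(prop-1-en-2-yl)oxolane
Conditions: SOCl2, pyridine, CH2Cl2, −20 to 0 °C
Reagents that add atoms: none
Why: Pyridine-mediated E2 loss from the tertiary chlorosulfite (alcohol dehydration) removes one of six methyl hydrogens in preference to the single hindered ring hydrogen next to oxygen, the known way from 2-hydroxypropan-2-yl cyclic ethers to isopropenyl ethers, and touches no stereocentre.

Step 3
Reactants: 4 isopropenyl vinyl oxolane
Product: 5 (2R,5S)-2-ethenyl-2-methyl-5-(2-methyloxiran-2-yl)oxolane (both oxirane epimers)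
Conditions: mCPBA (1.0 equiv), NaHCO3, CH2Cl2, 0 °C
Reagents that add atoms: 3-chloroperoxybenzoic acid, OOC(=O)c1cccc(Cl)c1
Why: Prilezhaev epoxidation is faster at the 1,1-disubstituted alkene than at the monosubstituted vinyl group, so one equivalent masks the isopropenyl unit as an ozone-stable latent allylic alcohol; the new oxirane centre becomes sp2 in step 11, so its configuration does not matter.

Step 4
Reactants: 5 epoxy vinyl oxolane
Product: 7 (2R,5S)-2-methyl-5-(2-methyloxiran-2-yl)oxolane-2-carbaldehyde, via secondary ozonide 6 (not isolated)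
Conditions: O3, CH2Cl2, −78 °C; then PPh3, −78 °C to rt
Reagents that add atoms: ozone, [O-][O+]=O
Why: Ozonolysis and reductive work-up cleave the only remaining alkene to a non-enolisable aldehyde on the quaternary carbon, which therefore cannot epimerise, and the oxirane and ether are inert to ozone at low temperature.

Step 5
Reactants: 8 diethyl furan-3,4-dicarboxylate
Product: 9 furan-3,4-diyldimethanol
Conditions: LiAlH4, THF, 0 °C to rt
Reagents that add atoms: none
Why: LiAlH4 reduction of both esters to primary alcohols is routine and does not touch the furan.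

Step 6
Reactants: 9 furan-3,4-diyldimethanol
Product: 11 [4-({[tert-butyl(dimethyl)silyl]oxy}methyl)furan-3-yl]methanol, via monosodium alkoxide 10 (not isolated)
Conditions: NaH (1.0 equiv), THF, 0 °C to rt; then TBSCl (1.0 equiv)
Reagents that add atoms: tert-butyl(chloro)dimethylsilane, CC(C)(C)[Si](C)(C)Cl
Why: Monodeprotonation of the symmetrical diol gives a poorly soluble monoalkoxide that is silylated once (desymmetrising monosilylation).

Step 7
Reactants: 11 mono-silyl ether
Product: 12 4-({[tert-butyl(dimethyl)silyl]oxy}methyl)furan-3-carbaldehyde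
Conditions: MnO2, CH2Cl2, rt
Reagents that add atoms: none
Why: MnO2 oxidises the furylic, benzylic-type primary alcohol to the aldehyde without over-oxidation and without affecting the silyl ether.

Step 8
Reactants: 12 furan aldehyde
Product: 13 tert-butyl{[4-(1,3-dioxolan-2-yl)furan-3-yl]methoxy}dimethylsilane
Conditions: Me3SiOCH2CH2OSiMe3, Me3SiOTf (cat.), CH2Cl2, −78 °C; pyridine quench
Reagents that add atoms: 1,2-bis(trimethylsilyloxy)ethane, C[Si](C)(C)OCCO[Si](C)(C)C
Why: Silyl-triflate-catalysed acetalisation with the bis-silyl ether of ethylene glycol runs at low temperature without protic acid or water, so silyl ether and furan survive, and the dioxolane masks the C8 aldehyde and later directs metalation.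

Step 9
Reactants: 13 furan dioxolane; 7 epoxy aldehyde
Product: 17 C5 S-methyl xanthate of the coupled furyl carbinol, via 2-lithiofuran 14 (not isolated), via lithium alkoxide 15 (not isolated), via lithium xanthate 16 (not isolated)
Conditions: 13, n-BuLi, THF, −78 to −20 °C; 7, −78 °C; CS2, −78 to 0 °C; MeI, 0 °C to rt
Reagents that add atoms: carbon disulfide, S=C=S; iodomethane, CI
Why: The dioxolane oxygens bind lithium and direct deprotonation to the furan α-carbon next to the acetal (directed ortho-metalation) and not to the α-carbon beside the bulky, weakly coordinating silyloxymethyl group, the furyllithium adds to the non-enolisable aldehyde faster than to the oxirane, and the alkoxide is converted in the same flask into the S-methyl xanthate; the C5 carbinol centre is removed in step 10, so both epimers are used.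

Step 10
Reactants: 17 xanthate
Product: 18 2-(oxolanylmethyl)furan with C5 as CH2 (oxirane, dioxolane and silyl ether retained)
Conditions: Bu3SnH, AIBN (cat.), toluene, 90 °C
Reagents that add atoms: none
Why: Barton–McCombie deoxygenation passes through a furan-stabilised C5 radical that has neither a β-hydrogen nor an alkene to cyclise onto, since the isopropenyl unit is still an oxirane, and hydrogen transfer from the stannane gives the C5 methylene without touching the quaternary C4.

Step 11
Reactants: 18 epoxide
Product: 19 allylic alcohol [2-substituted prop-2-en-1-ol on C1]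
Conditions: Et2AlCl, LiTMP (lithium 2,2,6,6-tetramethylpiperidide), toluene, 0 °C; aq. potassium sodium tartrate
Reagents that add atoms: none
Why: The aluminium amide formed in the flask binds the oxirane oxygen and removes a syn proton from the unhindered methyl group (epoxide to allylic alcohol isomerisation), breaking the tertiary C10–O bond, so both oxirane epimers converge on one 2-substituted prop-2-en-1-ol, and the non-nucleophilic reagent leaves silyl ether, acetal and furan alone at 0 °C.

Step 12
Reactants: 19 allylic alcohol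
Product: 20 allylic bromide (dioxolane retained)
Conditions: CBr4, PPh3, CH2Cl2, 0 °C
Reagents that add atoms: carbon tetrabromide, BrC(Br)(Br)Br
Why: The Appel reaction turns the primary allylic alcohol into the bromide under neutral conditions, and since both allyl termini are CH2 groups direct and allylic displacement give the same compound.

Step 13
Reactants: 20 allylic bromide acetal
Product: 21 bromo aldehyde [cis-oxolane allylic bromide tethered to 3-formyl-4-(TBS-oxymethyl)furan]
Conditions: PPTS (cat.), acetone/H2O, rt
Reagents that add atoms: water, O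
Why: Mild acid hydrolysis of the furan-3-yl dioxolane proceeds through a well stabilised oxocarbenium ion under conditions that leave the primary silyl ether and the allylic bromide intact (acetal hydrolysis).

Step 14
Reactants: 21 bromo aldehyde
Product: 23 (1S,4R,8S) furan-fused oxygen-bridged cyclodecane bearing C8 hydroxyl plus C10 exocyclic methylene, via allylchromium dichloride 22 (not isolated)
Conditions: CrCl2 (8 equiv), THF, rt, syringe-pump addition of 21 (final 2 mM)
Reagents that add atoms: none
Why: Two equivalents of divalent chromium reduce the C–Br bond to an allyl complex of trivalent chromium, which adds to the furan aldehyde through a six-membered chair transition state (chromium, carbonyl oxygen, C8, C9, C10, C14) with allylic transposition. The closest known reaction is the intramolecular Nozaki–Hiyama allylation used to close ten-membered germacrane rings and larger carbocycles. The ten-membered ring is closed end to end by the C8–C9 bond in a 10-exo-trig attack on the carbonyl, helped by the cis-oxolane turn and the planar furan, which hold C9 and C8 on one side of the tether. The new C8 centre is set under substrate control by C1 and C4: the chair with the furyl group pseudo-equatorial and the tether on its outer face should be the least strained and should give the (8S) carbinol. The step needs cyclisation to outrun oligomerisation, secured by slow addition at high dilution, and chemoselectivity for the aldehyde, secured by the low basicity of the organochromium reagent, to which silyl ether, furan and oxolane are inert. Regiochemistry is not an issue because both allyl termini are CH2 groups and lead to the same C8–C9 bond and the same exocyclic C10 methylene.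

Step 15
Reactants: 23 macrocyclic homoallylic alcohol
Product: 25 (1S,4R,8S,10S) 8,10,14-triol, via osmate ester 24 (not isolated)
Conditions: OsO4 (1.05 equiv), TMEDA, CH2Cl2, −78 °C; then aq. Na2SO3, THF, 40 °C
Reagents that add atoms: osmium tetroxide, O=[Os](=O)(=O)=O
Why: The OsO4–diamine complex accepts a hydrogen bond from the C8 hydroxyl and is delivered to the face of the exocyclic alkene that this hydroxyl can reach (hydroxyl-directed dihydroxylation of a homoallylic alcohol), which should set the C10–O bond cis to the C8–O bond, while the aromatic furan, which peracid or metal-peroxide epoxidants would attack, is osmylated much more slowly than the isolated alkene.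

Step 16
Reactants: 25 triol
Product: 26 C14 primary tosylate
Conditions: TsCl, Et3N, Bu2SnO (cat.), CH2Cl2, 0 °C to rt
Reagents that add atoms: 4-methylbenzenesulfonyl chloride, Cc1ccc(cc1)S(Cl)(=O)=O
Why: Catalytic Bu2SnO forms a stannylene acetal with the 1,2-diol and activates its primary oxygen, so sulfonylation should take place at C14–OH and not at the hindered secondary C8–OH or the tertiary C10–OH (tin-mediated regioselective monotosylation).

Step 17
Reactants: 26 tosylate
Product: 28 (1S,4R,8S,10R) 8,10-diol carrying the C14 methyl group, via spiro-epoxide 27 (not isolated)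
Conditions: LiEt3BH, THF, 0 °C to rt
Reagents that add atoms: none
Why: The tertiary C10 alkoxide displaces the neighbouring tosylate to a spiro-epoxide with the C10–O bond intact, and triethylborohydride opens it by SN2 attack at the unhindered CH2 (hydride opening of an epoxide), so C10 keeps the configuration set in step 15 (its descriptor changes from S to R through the priority change only) and C14 becomes the methyl group.

Step 18
Reactants: 28 diol
Product: 29 C8 methacrylate
Conditions: methacrylic anhydride, Et3N, DMAP (cat.), CH2Cl2, 0 °C to rt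
Reagents that add atoms: methacrylic anhydride, CC(=C)C(=O)OC(=O)C(C)=C
Why: DMAP-catalysed acylation esterifies the secondary C8 hydroxyl, the hindered tertiary C10 hydroxyl does not react under these conditions, and the C8 configuration is retained because the C–O bond is not broken.

Step 19
Reactants: 29 silyl ether
Product: 30 C13 primary alcohol
Conditions: HF·pyridine, pyridine, THF, 0 °C to rt
Reagents that add atoms: none
Why: Buffered fluoride cleaves the primary silyl ether (desilylation) without harming the methacrylate, the furan or the tertiary alcohol.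

Step 20
Reactants: 30 primary alcohol
Product: 31 C13 acetate
Conditions: Ac2O, pyridine, CH2Cl2, 0 °C to rt
Reagents that add atoms: acetic anhydride, CC(=O)OC(C)=O
Why: Acetylation without an acyl-transfer catalyst esterifies the primary C13 hydroxyl and leaves the tertiary C10 hydroxyl free; capping C13 before the furan is opened keeps this hydroxyl from closing a new furan onto the C6 carbonyl of the later keto-acid tautomer.

Step 21
Reactants: 31 furan
Product: 33 γ-hydroxybutenolide (C6 hemiketal epimers), via furan endoperoxide 32 (not isolated)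
Conditions: O2, hν, tetraphenylporphyrin (cat.), CH2Cl2, −78 °C; then i-Pr2NEt, −78 °C to rt
Reagents that add atoms: oxygen, O=O
Why: Singlet oxygen adds across C6 and C12 of the electron-rich furan in a 4+2 cycloaddition far faster than it reacts with the electron-poor methacrylate, and the amine removes the only bridgehead hydrogen, at C12, so that O–O cleavage (Kornblum–DeLaMare fragmentation) gives the lactone carbonyl at C12 and the hemiketal hydroxyl at C6 with the required regiochemistry.

Step 22
Reactants: 33 γ-hydroxybutenolide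
Product: 35 target CNP0516045.1, via C6 acetate 34 (not isolated)
Conditions: Ac2O, Et3N, DMAP (cat.), CH2Cl2, 0 °C to rt
Reagents that add atoms: none
Why: Acetylation of the hemiketal hydroxyl and base-induced loss of acetic acid across C5–C6 (dehydration of a γ-hydroxybutenolide to a γ-ylidenebutenolide) give the conjugated dienolide: C5 carries the only β-hydrogens, the ten-membered ring accommodates only the isomer with C4 and C7 cis, which is (5E), and the hindered tertiary C10 hydroxyl should not be acetylated in the short reaction time.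

**Compound list**

1 | (R)-linalool, (3R)-3,7-dimethylocta-1,6-dien-3-ol | C=C[C@](C)(O)CCC=C(C)C | starting material
2 | (3R)-5-[(2R)-3,3-dimethyloxiran-2-yl]-3-methylpent-1-en-3-ol, (3R,6R)-6,7-epoxylinalool | C=C[C@](C)(O)CC[C@H]1OC1(C)C | intermediate (not isolated)
3 | cis-linalool oxide, 2-[(2S,5R)-5-ethenyl-5-methyloxolan-2-yl]propan-2-ol | CC(C)(O)[C@@H]1CC[C@](C)(C=C)O1 | intermediate
4 | (2R,5S)-2-ethenyl-2-methyl-5-(prop-1-en-2-yl)oxolane | CC(=C)[C@@H]1CC[C@](C)(C=C)O1 | intermediate
5 | (2R,5S)-2-ethenyl-2-methyl-5-(2-methyloxiran-2-yl)oxolane, both oxirane epimers | CC2(CO2)[C@@H]1CC[C@](C)(C=C)O1 | intermediate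
6 | 3-[(2R,5S)-2-methyl-5-(2-methyloxiran-2-yl)oxolan-2-yl]-1,2,4-trioxolane | CC2(CO2)[C@@H]1CC[C@](C)(C3OOCO3)O1 | intermediate (not isolated)
7 | (2R,5S)-2-methyl-5-(2-methyloxiran-2-yl)oxolane-2-carbaldehyde | CC2(CO2)[C@@H]1CC[C@](C)(C=O)O1 | intermediate
8 | diethyl furan-3,4-dicarboxylate | CCOC(=O)c1cocc1C(=O)OCC | starting material
9 | furan-3,4-diyldimethanol | OCc1cocc1CO | intermediate
10 | sodium [4-(hydroxymethyl)furan-3-yl]methanolate | [Na+].[O-]Cc1cocc1CO | intermediate (not isolated)
11 | [4-({[tert-butyl(dimethyl)silyl]oxy}methyl)furan-3-yl]methanol | OCc1cocc1CO[Si](C)(C)C(C)(C)C | intermediate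
12 | 4-({[tert-butyl(dimethyl)silyl]oxy}methyl)furan-3-carbaldehyde | O=Cc1cocc1CO[Si](C)(C)C(C)(C)C | intermediate
13 | tert-butyl{[4-(1,3-dioxolan-2-yl)furan-3-yl]methoxy}dimethylsilane | CC(C)(C)[Si](C)(C)OCc1cocc1C1OCCO1 | intermediate
14 | {4-({[tert-butyl(dimethyl)silyl]oxy}methyl)-3-(1,3-dioxolan-2-yl)furan-2-yl}lithium | CC(C)(C)[Si](C)(C)OCc1coc([Li])c1C1OCCO1 | intermediate (not isolated)
15 | lithium {4-({[tert-butyl(dimethyl)silyl]oxy}methyl)-3-(1,3-dioxolan-2-yl)furan-2-yl}[(2R,5S)-2-methyl-5-(2-methyloxiran-2-yl)oxolan-2-yl]methanolate, C5 and oxirane epimers | CC2(CO2)[C@@H]1CC[C@](C)(C(O[Li])c3occ(CO[Si](C)(C)C(C)(C)C)c3C4OCCO4)O1 | intermediate (not isolated)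
16 | lithium O-{[4-({[tert-butyl(dimethyl)silyl]oxy}methyl)-3-(1,3-dioxolan-2-yl)furan-2-yl][(2R,5S)-2-methyl-5-(2-methyloxiran-2-yl)oxolan-2-yl]methyl} carbonodithioate | CC2(CO2)[C@@H]1CC[C@](C)(C(OC(=S)S[Li])c3occ(CO[Si](C)(C)C(C)(C)C)c3C4OCCO4)O1 | intermediate (not isolated)
17 | O-{[4-({[tert-butyl(dimethyl)silyl]oxy}methyl)-3-(1,3-dioxolan-2-yl)furan-2-yl][(2R,5S)-2-methyl-5-(2-methyloxiran-2-yl)oxolan-2-yl]methyl} S-methyl carbonodithioate, C5 and oxirane epimers | CC2(CO2)[C@@H]1CC[C@](C)(C(OC(=S)SC)c3occ(CO[Si](C)(C)C(C)(C)C)c3C4OCCO4)O1 | intermediate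
18 | tert-butyl{[4-(1,3-dioxolan-2-yl)-5-{[(2R,5S)-2-methyl-5-(2-methyloxiran-2-yl)oxolan-2-yl]methyl}furan-3-yl]methoxy}dimethylsilane, oxirane epimers | CC2(CO2)[C@@H]1CC[C@](C)(Cc3occ(CO[Si](C)(C)C(C)(C)C)c3C4OCCO4)O1 | intermediate
19 | 2-[(2S,5R)-5-{[4-({[tert-butyl(dimethyl)silyl]oxy}methyl)-3-(1,3-dioxolan-2-yl)furan-2-yl]methyl}-5-methyloxolan-2-yl]prop-2-en-1-ol | OCC(=C)[C@@H]1CC[C@](C)(Cc3occ(CO[Si](C)(C)C(C)(C)C)c3C4OCCO4)O1 | intermediate
20 | {[5-{[(2R,5S)-5-(3-bromoprop-1-en-2-yl)-2-methyloxolan-2-yl]methyl}-4-(1,3-dioxolan-2-yl)furan-3-yl]methoxy}(tert-butyl)dimethylsilane | BrCC(=C)[C@@H]1CC[C@](C)(Cc3occ(CO[Si](C)(C)C(C)(C)C)c3C4OCCO4)O1 | intermediate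
21 | 2-{[(2R,5S)-5-(3-bromoprop-1-en-2-yl)-2-methyloxolan-2-yl]methyl}-4-({[tert-butyl(dimethyl)silyl]oxy}methyl)furan-3-carbaldehyde (key-step precursor) | BrCC(=C)[C@@H]1CC[C@](C)(Cc2occ(CO[Si](C)(C)C(C)(C)C)c2C=O)O1 | intermediate
22 | dichloro{2-[(2S,5R)-5-{[4-({[tert-butyl(dimethyl)silyl]oxy}methyl)-3-formylfuran-2-yl]methyl}-5-methyloxolan-2-yl]prop-2-en-1-yl}chromium (allyl complex of trivalent chromium) | Cl[Cr](Cl)CC(=C)[C@@H]1CC[C@](C)(Cc2occ(CO[Si](C)(C)C(C)(C)C)c2C=O)O1 | intermediate (not isolated)
23 | (1S,4R,8S)-13-{[tert-butyl(dimethyl)silyl]oxy}-1,4:6,12-diepoxygermacra-6,10(14),11-trien-8-ol (furan-fused, oxygen-bridged cyclodecane; key-step product) | O[C@H]1CC(=C)[C@@H]2CC[C@](C)(Cc3occ(CO[Si](C)(C)C(C)(C)C)c31)O2 | intermediate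
24 | cyclic C10,C14 osmate ester of 23 (hexavalent osmium), TMEDA adduct | O[C@H]1C[C@@](C4)(O[Os](=O)(=O)O4)[C@@H]2CC[C@](C)(Cc3occ(CO[Si](C)(C)C(C)(C)C)c31)O2.CN(C)CCN(C)C | intermediate (not isolated)
25 | (1S,4R,8S,10S)-13-{[tert-butyl(dimethyl)silyl]oxy}-1,4:6,12-diepoxygermacra-6,11-diene-8,10,14-triol | O[C@H]1C[C@@](CO)(O)[C@@H]2CC[C@](C)(Cc3occ(CO[Si](C)(C)C(C)(C)C)c31)O2 | intermediate
26 | (1S,4R,8S,10S)-13-{[tert-butyl(dimethyl)silyl]oxy}-8,10-dihydroxy-1,4:6,12-diepoxygermacra-6,11-dien-14-yl 4-methylbenzenesulfonate | O[C@H]1C[C@@](COS(=O)(=O)c4ccc(C)cc4)(O)[C@@H]2CC[C@](C)(Cc3occ(CO[Si](C)(C)C(C)(C)C)c31)O2 | intermediate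
27 | (1S,4R,8S,10S)-13-{[tert-butyl(dimethyl)silyl]oxy}-1,4:6,12:10,14-triepoxygermacra-6,11-dien-8-ol (spiro-epoxide) | O[C@H]1C[C@@](C4)(O4)[C@@H]2CC[C@](C)(Cc3occ(CO[Si](C)(C)C(C)(C)C)c31)O2 | intermediate (not isolated)
28 | (1S,4R,8S,10R)-13-{[tert-butyl(dimethyl)silyl]oxy}-1,4:6,12-diepoxygermacra-6,11-diene-8,10-diol | O[C@H]1C[C@@](C)(O)[C@@H]2CC[C@](C)(Cc3occ(CO[Si](C)(C)C(C)(C)C)c31)O2 | intermediate
29 | (1S,4R,8S,10R)-13-{[tert-butyl(dimethyl)silyl]oxy}-10-hydroxy-1,4:6,12-diepoxygermacra-6,11-dien-8-yl 2-methylprop-2-enoate | C=C(C)C(=O)O[C@H]1C[C@@](C)(O)[C@@H]2CC[C@](C)(Cc3occ(CO[Si](C)(C)C(C)(C)C)c31)O2 | intermediate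
30 | (1S,4R,8S,10R)-10,13-dihydroxy-1,4:6,12-diepoxygermacra-6,11-dien-8-yl 2-methylprop-2-enoate | C=C(C)C(=O)O[C@H]1C[C@@](C)(O)[C@@H]2CC[C@](C)(Cc3occ(CO)c31)O2 | intermediate
31 | (1S,4R,8S,10R)-13-acetoxy-10-hydroxy-1,4:6,12-diepoxygermacra-6,11-dien-8-yl 2-methylprop-2-enoate | C=C(C)C(=O)O[C@H]1C[C@@](C)(O)[C@@H]2CC[C@](C)(Cc3occ(COC(C)=O)c31)O2 | intermediate
32 | 6,12-epidioxide (furan endoperoxide) of 31, C6/C12 epimers | C=C(C)C(=O)O[C@H]1C[C@@](C)(O)[C@@H]2CC[C@](C)(CC34OOC(O3)C(COC(C)=O)=C41)O2 | intermediate (not isolated)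
33 | (1S,4R,8S,10R)-13-acetoxy-1,4-epoxy-6,10-dihydroxy-12-oxo-6,12-epoxygermacr-7(11)-en-8-yl 2-methylprop-2-enoate (γ-hydroxybutenolide, C6 epimers) | C=C(C)C(=O)O[C@H]1C[C@@](C)(O)[C@@H]2CC[C@](C)(CC3(O)OC(=O)C(COC(C)=O)=C31)O2 | intermediate
34 | C6 acetate of 33 (6,13-diacetoxy butenolide, C6 epimers) | C=C(C)C(=O)O[C@H]1C[C@@](C)(O)[C@@H]2CC[C@](C)(CC3(OC(C)=O)OC(=O)C(COC(C)=O)=C31)O2 | intermediate (not isolated)
35 | CNP0516045.1, (1S,4R,5E,8S,10R)-13-acetoxy-1,4-epoxy-10-hydroxy-12-oxo-6,12-epoxygermacra-5,7(11)-dien-8-yl 2-methylprop-2-enoate | C=C(C)C(=O)O[C@H]1C[C@@](C)(O)[C@@H]2CC[C@](C)(/C=C3/OC(=O)C(COC(C)=O)=C31)O2 | target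

**Step count and risks**

Total steps: 22. Longest linear sequence: 18 steps (steps 1–4 and 9–22 from (R)-linalool; the furan branch, steps 5–8 and 9–22, has the same length).

The three steps most likely to fail:

Step 14 (ring closure). The aldehyde may be attacked on its other face in the cyclic transition state, so that the C8 epimer becomes the main carbinol; oligomerisation is countered by dilution and is the lesser concern. The fallback sets out from 21 and comes back at 23. The same CrCl2 closure is run without regard to the C8 outcome. The resulting (8R) carbinol F1, alone or mixed with 23, is oxidised with MnO2 in CH2Cl2 to the furyl ketone F2. F2 is then reduced under reagent control with (R)-2-methyl-CBS-oxazaborolidine and BH3·SMe2 in THF at −20 °C (Corey–Bakshi–Shibata reduction). With the furan as the large aryl-type group this should deliver the (8S) alcohol 23.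

Step 15 (directed dihydroxylation). Hydrogen-bond delivery across the flexible ring may be too weak, so that osmylation of both alkene faces gives a mixture at C10. The fallback sets out from 23 and comes back at 28. Dihydroxylation with OsO4 (cat.) and N-methylmorpholine N-oxide in acetone/water is accepted as unselective and gives 25 together with the C10-epimeric triol F3. NaIO4 in THF/water cleaves both glycols to the single β-hydroxy ketone F4. MeMgBr in CH2Cl2/Et2O at −78 °C then adds to the magnesium chelate of the C8 alkoxide and the C10 carbonyl (1,3-chelation-controlled Grignard addition). This should place the C10–O bond cis to C8–O and supplies C14, giving 28 directly and bypassing 26 and 27.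

Step 11 (epoxide isomerisation). The base may remove the ring C1 hydrogen instead of a methyl hydrogen, or the Lewis acid may open the tertiary oxirane carbon and trigger rearrangement. The fallback sets out from 18 and comes back at 19. LiPPh2 in THF opens the oxirane at its CH2 terminus to the β-hydroxy phosphine F5. MeI quaternises the phosphorus, and the betaine collapses to the isopropenyl compound F6 (phosphorus-mediated epoxide deoxygenation). Catalytic SeO2 with t-BuOOH in CH2Cl2 then oxidises the allylic methyl group of F6 by an ene reaction and 2,3-sigmatropic shift to the allylic alcohol 19.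

Further compounds
F1 | step 14 | (1S,4R,8R)-13-{[tert-butyl(dimethyl)silyl]oxy}-1,4:6,12-diepoxygermacra-6,10(14),11-trien-8-ol (C8 epimer of 23) | O[C@@H]1CC(=C)[C@@H]2CC[C@](C)(Cc3occ(CO[Si](C)(C)C(C)(C)C)c31)O2
F2 | step 14 | (1S,4R)-13-{[tert-butyl(dimethyl)silyl]oxy}-1,4:6,12-diepoxygermacra-6,10(14),11-trien-8-one | O=C1CC(=C)[C@@H]2CC[C@](C)(Cc3occ(CO[Si](C)(C)C(C)(C)C)c31)O2
F3 | step 15 | (1S,4R,8S,10R)-13-{[tert-butyl(dimethyl)silyl]oxy}-1,4:6,12-diepoxygermacra-6,11-diene-8,10,14-triol (C10 epimer of 25) | O[C@H]1C[C@](CO)(O)[C@@H]2CC[C@](C)(Cc3occ(CO[Si](C)(C)C(C)(C)C)c31)O2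
F4 | step 15 | (1S,4R,8S)-13-{[tert-butyl(dimethyl)silyl]oxy}-8-hydroxy-1,4:6,12-diepoxy-14-norgermacra-6,11-dien-10-one | O[C@H]1CC(=O)[C@@H]2CC[C@](C)(Cc3occ(CO[Si](C)(C)C(C)(C)C)c31)O2
F5 | step 11 | 2-[(2S,5R)-5-{[4-({[tert-butyl(dimethyl)silyl]oxy}methyl)-3-(1,3-dioxolan-2-yl)furan-2-yl]methyl}-5-methyloxolan-2-yl]-1-(diphenylphosphanyl)propan-2-ol, carbinol epimers | CC(O)(CP(c5ccccc5)c5ccccc5)[C@@H]1CC[C@](C)(Cc3occ(CO[Si](C)(C)C(C)(C)C)c3C4OCCO4)O1
F6 | step 11 | tert-butyl{[4-(1,3-dioxolan-2-yl)-5-{[(2R,5S)-2-methyl-5-(prop-1-en-2-yl)oxolan-2-yl]methyl}furan-3-yl]methoxy}dimethylsilane | CC(=C)[C@@H]1CC[C@](C)(Cc3occ(CO[Si](C)(C)C(C)(C)C)c3C4OCCO4)O1
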